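**Plan**

- Retrosynthesis: the two benzyl–oxygen bonds (O5 and O4') are cut last. Ring B is then opened at C2'–C3', C4'–C5' and C1'–C2' into a coumarin-3-yl enone diazo ketone and benzyloxyethyne.
- Enabling feature: ring B is a resorcinol bound through C1' to C3 of the coumarin, with oxygen on C2' and C4'. A ketene carbonyl carbon becomes C2'–OH and the oxygen-bearing carbon of an ynol ether becomes C4'.
- Earlier cuts: C–N2 (diazo transfer to a methyl ketone), CO–CH3 (acyl chloride plus methylzinc), C6–CH2 of the prenyl group (Claisen shift from O5), and C3–C4/O1–C2 of the pyranone (Knoevenagel–lactonisation with dimethyl glutaconate).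
- Forward order: ring A is bought as 2,4,6-trihydroxybenzaldehyde, the pyranone ring is closed second, the prenyl group is moved from O5 to C6, the side chain is turned into the diazo ketone, and ring B is built last.
- Stereochemistry: the target has no stereocentre. The E side-chain alkene from the glutaconate is carried through and ends as the C1'–C6' bond of ring B.

Key step: step 11

Remark: the diazo group is introduced by diazo transfer because diazomethane would add as a 1,3-dipole to the conjugated C=C bonds of an enoyl chloride and of the coumarin; the ring-B oxygen is carried as a benzyl ether because benzyloxyethyne, unlike an unsubstituted silyloxyethyne, has a dependable preparation, and O5 is benzylated too so that one step unmasks both.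

**Route**

Step 1
Reactants: 1 2,4,6-trihydroxybenzaldehyde
Product: 2 2,6-dihydroxy-4-methoxybenzaldehyde
Conditions: MeI (1.0 equiv), K2CO3 (1.0 equiv), acetone, rt
Reagents that add atoms: iodomethane, CI
Why: Williamson etherification should take the C4 hydroxyl, which is the most acidic one and the only one not hydrogen-bonded to the aldehyde, so that one equivalent of MeI stops at the monomethyl ether.

Step 2
Reactants: 2 2,6-dihydroxy-4-methoxybenzaldehyde; 3 dimethyl (E)-pent-2-enedioate (dimethyl glutaconate)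
Product: 5 methyl (E)-3-(5-hydroxy-7-methoxy-2-oxo-2H-chromen-3-yl)prop-2-enoate, via Knoevenagel adduct 4 (not isolated)
Conditions: piperidine (0.2 equiv), AcOH (0.2 equiv), MeOH, 65 °C
Reagents that add atoms: none
Why: Knoevenagel condensation at the doubly activated C2 methylene of the glutaconate gives 4, and lactonisation of an ortho phenol onto the neighbouring ester closes the pyranone ring; the aldehyde is symmetric, so either hydroxyl gives the same coumarin, and the E acrylate of 3 is retained.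

Step 3
Reactants: 5 methyl (E)-3-(5-hydroxy-7-methoxy-2-oxo-2H-chromen-3-yl)prop-2-enoate; 6 3-chloro-3-methylbut-1-yne
Product: 7 methyl (E)-3-[7-methoxy-5-(2-methylbut-3-yn-2-yloxy)-2-oxo-2H-chromen-3-yl]prop-2-enoate
Conditions: DBU (1.3 equiv), CuCl2·2H2O (1 mol %), MeCN, 0 °C
Reagents that add atoms: none
Why: copper-catalysed substitution of the tertiary propargylic chloride by the phenoxide (Godfrey conditions) is the standard entry to aryl 1,1-dimethylpropargyl ethers and runs cold enough to spare the unsaturated ester and the lactone.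

Step 4
Reactants: 7 methyl (E)-3-[7-methoxy-5-(2-methylbut-3-yn-2-yloxy)-2-oxo-2H-chromen-3-yl]prop-2-enoate
Product: 8 methyl (E)-3-[7-methoxy-5-(2-methylbut-3-en-2-yloxy)-2-oxo-2H-chromen-3-yl]prop-2-enoate
Conditions: H2 (1 atm), Pd/CaCO3 poisoned with Pb(OAc)2 (Lindlar catalyst), quinoline, EtOAc, rt
Reagents that add atoms: none
Why: Lindlar semihydrogenation reduces the terminal alkyne to the alkene and should leave the conjugated acrylate and the coumarin C3–C4 bond untouched.

Step 5
Reactants: 8 methyl (E)-3-[7-methoxy-5-(2-methylbut-3-en-2-yloxy)-2-oxo-2H-chromen-3-yl]prop-2-enoate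
Product: 10 methyl (E)-3-[5-hydroxy-7-methoxy-6-(3-methylbut-2-enyl)-2-oxo-2H-chromen-3-yl]prop-2-enoate, via dienone 9 (not isolated)
Conditions: PhNEt2, 130 °C
Reagents that add atoms: none
Why: aromatic Claisen rearrangement of the 1,1-dimethylallyl ether delivers the allyl terminus to C6, the only free ortho position of O5 (C4a is the ring fusion), and enolisation of dienone 9 gives the 6-prenyl phenol.

Step 6
Reactants: 10 methyl (E)-3-[5-hydroxy-7-methoxy-6-(3-methylbut-2-enyl)-2-oxo-2H-chromen-3-yl]prop-2-enoate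
Product: 11 methyl (E)-3-[5-(benzyloxy)-7-methoxy-6-(3-methylbut-2-enyl)-2-oxo-2H-chromen-3-yl]prop-2-enoate
Conditions: BnBr (1.3 equiv), K2CO3 (2 equiv), DMF, rt
Reagents that add atoms: benzyl bromide, BrCc1ccccc1
Why: Williamson benzylation of the C5 phenol gives an ether that should survive hydroxide, organozinc, amide base and light and that leaves together with the ring-B benzyl ether at the end.

Step 7
Reactants: 11 methyl (E)-3-[5-(benzyloxy)-7-methoxy-6-(3-methylbut-2-enyl)-2-oxo-2H-chromen-3-yl]prop-2-enoate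
Product: 13 (E)-3-[5-(benzyloxy)-7-methoxy-6-(3-methylbut-2-enyl)-2-oxo-2H-chromen-3-yl]prop-2-enoic acid, via ring-opened trilithium coumarinate 12 (not isolated)
Conditions: LiOH·H2O (4 equiv), THF/H2O, rt, dark; then 1 M HCl to pH 2, rt
Reagents that add atoms: lithium hydroxide, [Li+].[OH-]
Why: saponification of the methyl ester, in which hydroxide also opens the lactone to the (Z)-coumarinate 12; this re-lactonises on acidification because the phenol and the carboxyl group stay cis on the double bond.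

Step 8
Reactants: 13 (E)-3-[5-(benzyloxy)-7-methoxy-6-(3-methylbut-2-enyl)-2-oxo-2H-chromen-3-yl]prop-2-enoic acid
Product: 15 (E)-4-[5-(benzyloxy)-7-methoxy-6-(3-methylbut-2-enyl)-2-oxo-2H-chromen-3-yl]but-3-en-2-one, via acid chloride 14 (not isolated)
Conditions: Me2C=C(Cl)NMe2 (1.1 equiv), CH2Cl2, 0 °C to rt; then MeZnCl (1.5 equiv), Pd(PPh3)4 (5 mol %), THF, 0 °C to rt
Reagents that add atoms: methylzinc chloride, C[Zn]Cl; 1-chloro-N,N,2-trimethylprop-1-en-1-amine, CC(C)=C(Cl)N(C)C (its chlorine is present only in 14)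
Why: Ghosez's reagent forms the acid chloride without releasing HCl, which protects the prenyl alkene, and the Negishi acylation of the acyl chloride with the organozinc should give the methyl ketone without addition to the lactone or the enone.

Step 9
Reactants: 15 (E)-4-[5-(benzyloxy)-7-methoxy-6-(3-methylbut-2-enyl)-2-oxo-2H-chromen-3-yl]but-3-en-2-one
Product: 18 (E)-4-[5-(benzyloxy)-7-methoxy-6-(3-methylbut-2-enyl)-2-oxo-2H-chromen-3-yl]-1-diazobut-3-en-2-one, via lithium enolate 16 (not isolated), via trifluoroacetyl diketone 17 (not isolated)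
Conditions: LiN(SiMe3)2 (1.1 equiv), THF, −78 °C; CF3CO2CH2CF3 (1.2 equiv), −78 °C; aq. HCl work-up; then MsN3 (1.5 equiv), Et3N (1.5 equiv), H2O (1 equiv), MeCN, rt, dark
Reagents that add atoms: methanesulfonyl azide, CS(=O)(=O)N=[N+]=[N-]; 2,2,2-trifluoroethyl trifluoroacetate, O=C(OCC(F)(F)F)C(F)(F)F (its trifluoroacetyl group is present only in 17)
Why: detrifluoroacetylative diazo transfer (Danheiser's method for α,β-unsaturated α'-diazo ketones), in which the kinetic methyl enolate 16 is trifluoroacetylated to 17 and 17 takes the diazo group from MsN3 while the trifluoroacetyl group leaves on the sulfonamide.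

Step 10
Reactants: 19 benzyl alcohol; 20 trichloroethylene
Product: 24 benzyloxyethyne (benzyl ethynyl ether), via dichlorovinyl ether 21 (not isolated), via chloroethynyl ether 22 (not isolated), via lithium acetylide 23 (not isolated)
Conditions: KH (1.1 equiv), THF, 0 °C; Cl2C=CHCl, −50 °C to rt; n-BuLi (2.4 equiv), −78 to −40 °C; MeOH, −78 °C; kept as a cold solution
Reagents that add atoms: none
Why: Greene's one-pot alkynyl ether synthesis, in which alkoxide addition–elimination on trichloroethylene gives 21, n-BuLi effects dehydrochlorination to 22 and chlorine–lithium exchange to 23, and protonation gives the terminal ynol ether; it is stored cold because benzyl alkynyl ethers rearrange sigmatropically on warming.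

Step 11
Reactants: 18 (E)-4-[5-(benzyloxy)-7-methoxy-6-(3-methylbut-2-enyl)-2-oxo-2H-chromen-3-yl]-1-diazobut-3-en-2-one; 24 benzyloxyethyne
Product: 29 5-(benzyloxy)-3-[4-(benzyloxy)-2-hydroxyphenyl]-7-methoxy-6-(3-methylbut-2-enyl)-2H-chromen-2-one, via vinylketene 25 (not isolated), via cyclobutenone 26 (not isolated), via dienylketene 27 (not isolated), via cyclohexadienone 28 (not isolated)
Conditions: 24 (3 equiv), ClCH2CH2Cl (0.05 M, degassed), hν (medium-pressure Hg lamp, Pyrex, λ > 300 nm), rt; then 80 °C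
Reagents that add atoms: none
Why: Light expels N2 from 18 and the alkenyl group migrates to the carbene carbon (photo-Wolff rearrangement) to give the E vinylketene 25, whose carbonyl carbon is attacked by the unsubstituted, nucleophilic carbon of ynol ether 24 so that a [2+2] cycloaddition gives 3-benzyloxy-4-alkenylcyclobutenone 26 with the new bonds C2'–C3' and C4'–C5'. A 4π electrocyclic opening of 26 gives dienylketene 27, a 6π electrocyclisation of 27 forms C1'–C2' and closes ring B, and enolisation of cyclohexadienone 28 gives the phenol. The closest known reaction is the photochemical Danheiser benzannulation of α,β-unsaturated α'-diazo ketones with alkoxy- and siloxyalkynes. Ring B is thus closed by a pericyclic 6π closure of a six-carbon chain assembled intermolecularly, and no stereocentre is formed. The step needs the regiochemistry of the [2+2] addition, which the polarisation of the ynol ether fixes so that its oxygen ends meta to the new hydroxyl at C4', and it needs the ketene to meet the alkyne first, which the E geometry of the side chain (C4 of the coumarin cannot reach the ketene carbon) and the excess of 24 are meant to secure. Irradiation above 300 nm addresses the diazo enone chromophore and spares the benzyl ethers.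

Step 12
Reactants: 29 5-(benzyloxy)-3-[4-(benzyloxy)-2-hydroxyphenyl]-7-methoxy-6-(3-methylbut-2-enyl)-2H-chromen-2-one
Product: 30 3-(2,4-dihydroxyphenyl)-5-hydroxy-7-methoxy-6-(3-methylbut-2-enyl)-2H-chromen-2-one (CNP0305155.0)
Conditions: BCl3 (5 equiv), C6HMe5 (6 equiv), CH2Cl2, −78 °C; then CHCl3/MeOH, −78 °C to rt
Reagents that add atoms: none
Why: Lewis-acid cleavage of the two aryl benzyl ethers with BCl3 at −78 °C, with pentamethylbenzene as a non-basic trap for the benzyl cation; the aryl methyl ether, the lactone and the prenyl alkene are expected to survive at this temperature.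

**Compound list**

1 | 2,4,6-trihydroxybenzaldehyde | O=Cc1c(O)cc(O)cc1O | starting material
2 | 2,6-dihydroxy-4-methoxybenzaldehyde | COc1cc(O)c(C=O)c(O)c1 | intermediate
3 | dimethyl (E)-pent-2-enedioate (dimethyl glutaconate) | COC(=O)C/C=C/C(=O)OC | starting material
4 | dimethyl (2E)-4-[(2,6-dihydroxy-4-methoxyphenyl)methylidene]pent-2-enedioate (new C=C geometry not fixed) | COC(=O)/C=C/C(C(=O)OC)=Cc1c(O)cc(OC)cc1O | intermediate
5 | methyl (E)-3-(5-hydroxy-7-methoxy-2-oxo-2H-chromen-3-yl)prop-2-enoate | COC(=O)/C=C/c1cc2c(O)cc(OC)cc2oc1=O | intermediate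
6 | 3-chloro-3-methylbut-1-yne | CC(C)(Cl)C#C | starting material
7 | methyl (E)-3-[7-methoxy-5-(2-methylbut-3-yn-2-yloxy)-2-oxo-2H-chromen-3-yl]prop-2-enoate | COC(=O)/C=C/c1cc2c(OC(C)(C)C#C)cc(OC)cc2oc1=O | intermediate
8 | methyl (E)-3-[7-methoxy-5-(2-methylbut-3-en-2-yloxy)-2-oxo-2H-chromen-3-yl]prop-2-enoate | COC(=O)/C=C/c1cc2c(OC(C)(C)C=C)cc(OC)cc2oc1=O | intermediate
9 | methyl (E)-3-[7-methoxy-6-(3-methylbut-2-enyl)-2,5-dioxo-5,6-dihydro-2H-chromen-3-yl]prop-2-enoate (racemic at C6) | COC(=O)/C=C/C1=CC2=C(OC1=O)C=C(OC)C(CC=C(C)C)C2=O | intermediate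
10 | methyl (E)-3-[5-hydroxy-7-methoxy-6-(3-methylbut-2-enyl)-2-oxo-2H-chromen-3-yl]prop-2-enoate | COC(=O)/C=C/c1cc2c(O)c(CC=C(C)C)c(OC)cc2oc1=O | intermediate
11 | methyl (E)-3-[5-(benzyloxy)-7-methoxy-6-(3-methylbut-2-enyl)-2-oxo-2H-chromen-3-yl]prop-2-enoate | COC(=O)/C=C/c1cc2c(OCc3ccccc3)c(CC=C(C)C)c(OC)cc2oc1=O | intermediate
12 | trilithium (2E,4Z)-4-{[2-(benzyloxy)-4-methoxy-3-(3-methylbut-2-enyl)-6-oxidophenyl]methylidene}pent-2-enedioate | [Li+].[Li+].[Li+].[O-]C(=O)/C=C/C(C(=O)[O-])=C/c1c([O-])cc(OC)c(CC=C(C)C)c1OCc1ccccc1 | intermediate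
13 | (E)-3-[5-(benzyloxy)-7-methoxy-6-(3-methylbut-2-enyl)-2-oxo-2H-chromen-3-yl]prop-2-enoic acid | OC(=O)/C=C/c1cc2c(OCc3ccccc3)c(CC=C(C)C)c(OC)cc2oc1=O | intermediate
14 | (E)-3-[5-(benzyloxy)-7-methoxy-6-(3-methylbut-2-enyl)-2-oxo-2H-chromen-3-yl]prop-2-enoyl chloride | ClC(=O)/C=C/c1cc2c(OCc3ccccc3)c(CC=C(C)C)c(OC)cc2oc1=O | intermediate
15 | (E)-4-[5-(benzyloxy)-7-methoxy-6-(3-methylbut-2-enyl)-2-oxo-2H-chromen-3-yl]but-3-en-2-one | CC(=O)/C=C/c1cc2c(OCc3ccccc3)c(CC=C(C)C)c(OC)cc2oc1=O | intermediate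
16 | lithium (3E)-4-[5-(benzyloxy)-7-methoxy-6-(3-methylbut-2-enyl)-2-oxo-2H-chromen-3-yl]buta-1,3-dien-2-olate | [Li]OC(=C)/C=C/c1cc2c(OCc3ccccc3)c(CC=C(C)C)c(OC)cc2oc1=O | intermediate
17 | (E)-6-[5-(benzyloxy)-7-methoxy-6-(3-methylbut-2-enyl)-2-oxo-2H-chromen-3-yl]-1,1,1-trifluorohex-5-ene-2,4-dione | FC(F)(F)C(=O)CC(=O)/C=C/c1cc2c(OCc3ccccc3)c(CC=C(C)C)c(OC)cc2oc1=O | intermediate
18 | (E)-4-[5-(benzyloxy)-7-methoxy-6-(3-methylbut-2-enyl)-2-oxo-2H-chromen-3-yl]-1-diazobut-3-en-2-one | [N-]=[N+]=CC(=O)/C=C/c1cc2c(OCc3ccccc3)c(CC=C(C)C)c(OC)cc2oc1=O | intermediate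
19 | benzyl alcohol | OCc1ccccc1 | starting material
20 | trichloroethylene | ClC=C(Cl)Cl | starting material
21 | benzyl (E)-1,2-dichlorovinyl ether | Cl/C=C(/Cl)OCc1ccccc1 | intermediate
22 | benzyl chloroethynyl ether | ClC#COCc1ccccc1 | intermediate
23 | lithium (benzyloxy)acetylide | [Li]C#COCc1ccccc1 | intermediate
24 | benzyloxyethyne (benzyl ethynyl ether) | C#COCc1ccccc1 | intermediate
25 | (E)-4-[5-(benzyloxy)-7-methoxy-6-(3-methylbut-2-enyl)-2-oxo-2H-chromen-3-yl]buta-1,3-dien-1-one | O=C=C/C=C/c1cc2c(OCc3ccccc3)c(CC=C(C)C)c(OC)cc2oc1=O | intermediate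
26 | 3-(benzyloxy)-4-{(E)-2-[5-(benzyloxy)-7-methoxy-6-(3-methylbut-2-enyl)-2-oxo-2H-chromen-3-yl]ethenyl}cyclobut-2-en-1-one (racemic) | O=C1C=C(OCc2ccccc2)C1/C=C/c1cc2c(OCc3ccccc3)c(CC=C(C)C)c(OC)cc2oc1=O | intermediate
27 | (3E,5E)-3-(benzyloxy)-6-[5-(benzyloxy)-7-methoxy-6-(3-methylbut-2-enyl)-2-oxo-2H-chromen-3-yl]hexa-1,3,5-trien-1-one | O=C=C/C(OCc1ccccc1)=C\C=C\c1cc2c(OCc3ccccc3)c(CC=C(C)C)c(OC)cc2oc1=O | intermediate
28 | 3-(benzyloxy)-6-[5-(benzyloxy)-7-methoxy-6-(3-methylbut-2-enyl)-2-oxo-2H-chromen-3-yl]cyclohexa-2,4-dien-1-one (racemic) | O=C1C=C(OCc2ccccc2)C=CC1c1cc2c(OCc3ccccc3)c(CC=C(C)C)c(OC)cc2oc1=O | intermediate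
29 | 5-(benzyloxy)-3-[4-(benzyloxy)-2-hydroxyphenyl]-7-methoxy-6-(3-methylbut-2-enyl)-2H-chromen-2-one | COc1cc2oc(=O)c(-c3ccc(OCc4ccccc4)cc3O)cc2c(OCc2ccccc2)c1CC=C(C)C | intermediate
30 | 3-(2,4-dihydroxyphenyl)-5-hydroxy-7-methoxy-6-(3-methylbut-2-enyl)-2H-chromen-2-one | COc1cc2oc(=O)c(-c3ccc(O)cc3O)cc2c(O)c1CC=C(C)C | target

**Count**

Total steps: 12. Longest linear sequence: 11 steps (steps 1 to 9, then 11 and 12); step 10 is a one-step side branch.

**Steps most likely to fail**

Step 11. Under irradiation the side-chain alkene can isomerise from E to Z. A Z vinylketene holds the ketene carbon next to C4 of the coumarin and can close onto it by 6π electrocyclisation before it meets the alkyne. The coumarin chromophore can also absorb and enter [2+2] photoaddition, and the ketene can be lost to traces of water.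

The fallback gives up the late ring construction and brings ring B in as an arylacetic acid; it sets out from 2 and comes back at 30. Commercial 2,4-dihydroxyphenylacetic acid would be perbenzylated (BnBr, K2CO3, DMF) to benzyl 2-[2,4-bis(benzyloxy)phenyl]acetate F1 and saponified (NaOH, aqueous MeOH; then HCl) to 2-[2,4-bis(benzyloxy)phenyl]acetic acid F2. Perkin–Oglialoro condensation of 2 with F2 (Ac2O, Et3N, 110 °C) should give 3-[2,4-bis(benzyloxy)phenyl]-7-methoxy-2-oxo-2H-chromen-5-yl acetate F3. Methanolysis of the aryl acetate (K2CO3, MeOH, 0 °C) should give 3-[2,4-bis(benzyloxy)phenyl]-5-hydroxy-7-methoxy-2H-chromen-2-one F4. The conditions of steps 3, 4 and 5 (with 6) would then lead through 3-[2,4-bis(benzyloxy)phenyl]-7-methoxy-5-(2-methylbut-3-yn-2-yloxy)-2H-chromen-2-one F5, 3-[2,4-bis(benzyloxy)phenyl]-7-methoxy-5-(2-methylbut-3-en-2-yloxy)-2H-chromen-2-one F6 and the Claisen dienone 3-[2,4-bis(benzyloxy)phenyl]-7-methoxy-6-(3-methylbut-2-enyl)-2H-chromene-2,5(6H)-dione F7 to 3-[2,4-bis(benzyloxy)phenyl]-5-hydroxy-7-methoxy-6-(3-methylbut-2-enyl)-2H-chromen-2-one F8. The conditions of step 12 would convert F8 into 30.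

Step 12. HCl released when BCl3 meets the phenols can protonate the prenyl alkene. The tertiary cation would then be captured by chloride or by the neighbouring C5 oxygen (chroman ring closure), most likely while the mixture warms during the quench.

The fallback replaces acid-mediated ionisation by neutral reductive C–O cleavage and leads from 29 straight to 30. 29 would be stirred with Pd/C (10 wt %) and 1,4-cyclohexadiene in EtOH/EtOAc at rt. Aryl benzyl ethers cleave fast under catalytic transfer hydrogenolysis, while an unconjugated trisubstituted alkene and the aryl-substituted coumarin C3–C4 bond are reduced only slowly. The reaction would be followed closely and stopped once the second benzyl group is gone. No new compound is made.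

Step 9. The lithium enolate can add in Michael fashion to C4 of a second coumarin before it is trifluoroacetylated, or the acylation can stay incomplete. The diazo ketone can also decompose in light or on acidic silica during isolation.

The fallback avoids a free metal enolate and the acyl activation; it sets out from 15 and comes back at 18. Soft enolisation (Me3SiOTf, Et3N, CH2Cl2, 0 °C) should give the silyl enol ether 5-(benzyloxy)-7-methoxy-6-(3-methylbut-2-enyl)-3-[(1E)-3-(trimethylsilyloxy)buta-1,3-dienyl]-2H-chromen-2-one F9. Bromination at the terminal carbon (NBS, THF, −78 °C) should give (E)-4-[5-(benzyloxy)-7-methoxy-6-(3-methylbut-2-enyl)-2-oxo-2H-chromen-3-yl]-1-bromobut-3-en-2-one F10. Treatment of F10 with N,N'-ditosylhydrazine and DBU (THF, 0 °C; Fukuyama's diazo synthesis from bromoacetyl compounds) would give 18 by N-alkylation and loss of two sulfinates.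

**Further compounds**

F1 | step 11 | benzyl 2-[2,4-bis(benzyloxy)phenyl]acetate | O=C(Cc1ccc(OCc2ccccc2)cc1OCc1ccccc1)OCc1ccccc1
F2 | step 11 | 2-[2,4-bis(benzyloxy)phenyl]acetic acid | OC(=O)Cc1ccc(OCc2ccccc2)cc1OCc1ccccc1
F3 | step 11 | 3-[2,4-bis(benzyloxy)phenyl]-7-methoxy-2-oxo-2H-chromen-5-yl acetate | COc1cc(OC(C)=O)c2cc(-c3ccc(OCc4ccccc4)cc3OCc3ccccc3)c(=O)oc2c1
F4 | step 11 | 3-[2,4-bis(benzyloxy)phenyl]-5-hydroxy-7-methoxy-2H-chromen-2-one | COc1cc(O)c2cc(-c3ccc(OCc4ccccc4)cc3OCc3ccccc3)c(=O)oc2c1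
F5 | step 11 | 3-[2,4-bis(benzyloxy)phenyl]-7-methoxy-5-(2-methylbut-3-yn-2-yloxy)-2H-chromen-2-one | COc1cc(OC(C)(C)C#C)c2cc(-c3ccc(OCc4ccccc4)cc3OCc3ccccc3)c(=O)oc2c1
F6 | step 11 | 3-[2,4-bis(benzyloxy)phenyl]-7-methoxy-5-(2-methylbut-3-en-2-yloxy)-2H-chromen-2-one | COc1cc(OC(C)(C)C=C)c2cc(-c3ccc(OCc4ccccc4)cc3OCc3ccccc3)c(=O)oc2c1
F7 | step 11 | 3-[2,4-bis(benzyloxy)phenyl]-7-methoxy-6-(3-methylbut-2-enyl)-2H-chromene-2,5(6H)-dione (racemic) | O=C1OC2=C(C=C1c1ccc(OCc3ccccc3)cc1OCc1ccccc1)C(=O)C(CC=C(C)C)C(OC)=C2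
F8 | step 11 | 3-[2,4-bis(benzyloxy)phenyl]-5-hydroxy-7-methoxy-6-(3-methylbut-2-enyl)-2H-chromen-2-one | COc1cc2oc(=O)c(-c3ccc(OCc4ccccc4)cc3OCc3ccccc3)cc2c(O)c1CC=C(C)C
F0 | step 12 | none | none
F9 | step 9 | 5-(benzyloxy)-7-methoxy-6-(3-methylbut-2-enyl)-3-[(1E)-3-(trimethylsilyloxy)buta-1,3-dienyl]-2H-chromen-2-one | C[Si](C)(C)OC(=C)/C=C/c1cc2c(OCc3ccccc3)c(CC=C(C)C)c(OC)cc2oc1=O
F10 | step 9 | (E)-4-[5-(benzyloxy)-7-methoxy-6-(3-methylbut-2-enyl)-2-oxo-2H-chromen-3-yl]-1-bromobut-3-en-2-one | BrCC(=O)/C=C/c1cc2c(OCc3ccccc3)c(CC=C(C)C)c(OC)cc2oc1=O
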